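## Structural features

CNP0130251.0 (15) consists of two fully substituted 1,4-benzoquinone rings joined through C3 of each by an unbranched, saturated tetradecane-1,14-diyl tether; ring A is a 2-hydroxy-5-methoxy-6-methylquinone and ring B a 2,5-dihydroxy-6-methylquinone. There is no stereocentre and no double-bond geometry, so every selectivity question is one of position on the rings. The hydroxyquinones are vinylogous acids, redox-active and sensitive to base and nucleophiles, and the ring A methoxy group is a vinylogous ester, so the quinones have to be unveiled last. The real difficulty is not the carbon framework but placing four oxygens on each ring and distinguishing ring A from ring B by a single O-methyl, which must sit next to the ring methyl and not next to the tether. In each ring the methyl group and the tether carbon are para and the other four positions carry oxygen, so each ring is a tetraoxygenated p-xylene whose second methyl carbon is C1 (ring A) or C14 (ring B) of the tether; the framework to be assembled is thus C28 (two C8 xylene units and a C12 chain), the twenty-ninth carbon of C29H40O8 being the O-methyl carbon. The key step exploits the benzylic carbons C1 and C14: each is turned into a nucleophile and bonded to C2 or C13, the ends of a C12 dielectrophile. A further useful feature belongs to reduced ring A: with methyl ethers on both oxygens beside the methyl and free hydroxyls beside the tether, either para methoxy/hydroxy pair oxidises to the same quinone, so the final oxidation needs no regiocontrol.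

## Logic of the disconnections

15 to 13 (through 14). No carbon–carbon bond is cut. Both quinone rings are traced back to arenes in which all eight ring C–O bonds already exist, six oxygens being masked as methoxymethyl (MOM) acetals and the two beside the ring A methyl as methyl ethers. The reason is that quinones would not survive carbanion chemistry, whereas fully substituted aryl ethers do. The gain is that the redox problem is postponed to the last operation. The demand on the forward step is that acid removes only the acetals, and that the oxidant converts the ring B tetrol of 14 into the dihydroxyquinone and ring A into the hydroxy-methoxy-quinone with loss of exactly one O-methyl.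

13 to 7, 8 and 9 (through 10, 11 and 12). The bonds C1–C2 and C13–C14 of the tether are cut. The benzylic methyl groups are the only C–H acidic sites of a hexasubstituted arene, so each half becomes a simple p-xylene and the chain a symmetrical dihalide: C42 falls to C14, C16 and C12. The forward step must metalate 7 at the methyl between the two acetal ethers and not at the one between the methyl ethers, must alkylate 9 only once, and must give cross-coupling rather than homo-coupling. The excess of 9 has to be removed before the second anion is introduced, since any dibromide left behind would consume that anion.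

7 and 8 to 6. Only O–C bonds are cut (two O–CH3 for 7, two O–CH2OMe for 8), so both coupling partners come from one diol and the preparative work is halved. The reacting methyl of 7 and both methyls of 8 also end up in the same environment, between two acetal ethers, so one set of metalation conditions should serve both. The demand is complete O-alkylation of two hindered phenols.

6 to 3 (through 4 and 5). The two aryl C–O bonds beside one methyl are cut back to C–Br bonds. This reduces a tetraoxygenated ring to a dioxygenated one. The demand is a double bromine–lithium exchange followed by borylation and oxidation on a hindered, electron-rich ring, without loss of the acetals.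

3 to 2. The two C–Br bonds are cut. The only free ring positions of 2 are the two that must become oxygenated, and both are activated ortho and para by the acetal ethers. The demand is nuclear rather than benzylic bromination under conditions that leave the acetals alone.

2 to 1. The two O–CH2OMe bonds are cut. 1 already holds both methyls para to each other and two of the four oxygens. The demand is only a clean double protection.

## Other disconnections considered

Alternative 1: Both rings would be built from acyclic material. The cut falls, in each ring, on the bond from the tether-bearing carbon to its neighbour and on the bond from one carbonyl carbon to the methyl-bearing carbon, which leads to the bis(enone) (4E,20E)-tetracosa-4,20-diene-3,22-dione A1 and two molecules of dimethyl malonate A2. In the forward key step, alkoxide-mediated conjugate addition of A2 to both enone termini of A1, followed by Claisen closure of each ethyl ketone enolate onto an ester, would give the tethered bis(dioxocyclohexanecarboxylate) A3 as its enolate; ester cleavage, decarboxylation and dehydrogenation would then lead to the tethered bis(2-methylresorcinol) A4. In its favour are cheap reagents, the absence of any organometallic step and a two-directional use of the symmetry. Against it, the two rings of A4 are identical, so the single O-methyl of ring A could only be introduced statistically, and each ring carries only two of its four oxygens, so four further aryl C–O bonds would have to be made on one molecule after an aromatisation. On structure the chosen plan is stronger, because it brings all eight oxygens and the ring A/ring B difference into the coupling. On mechanism Alternative 1 is the better plan, since enolate addition and Claisen closure raise no site-selectivity question of the kind that 7 poses. On step economy it is longer, because the synthesis of A1, the aromatisation, the oxygenation and the differentiation all come on top of the ring formation.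

Alternative 2: Both rings would be made by ring expansion of squaric-acid-derived cyclobutenones. The cut falls, in each ring, on the bond between a future quinone carbonyl carbon and the alkoxy-bearing carbon beside the tether, which leads to the tethered bis(4-alkenyl-4-hydroxycyclobutenone) A5, whose two four-membered rings differ in methoxy versus benzyloxy. In the forward key step, heating A5 would open each cyclobutenone to a dienylketene by a 4π electrocyclic opening, and a 6π closure with tautomerisation would give the bis(hydroquinone) A6. In its favour, every ring position is fixed by the substitution of the four-membered ring, all four oxygens per ring arrive differentiated, and A6 is one mild oxidation and two deprotections from the target. Against it, the doubly metalated bis(β-alkoxyvinyl) tether has to be made by halogen or tin exchange and is liable to β-elimination, it must add once to each of two different cyclobutenediones, and two thermolyses must proceed in one molecule. On structure Alternative 2 is the better plan for regiocontrol, because it removes the site-selectivity risk of the chosen route altogether. On mechanism the two plans are equal in one respect, since the sequential mono-addition problem is the same as the mono-alkylation of 9. On step economy the chosen plan is clearly shorter, since the tether and two cyclobutenediones each need their own sequence.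

Alternative 3: Both rings would be made by benzannulation of cyclobutenones with ynol ethers. Three ring bonds per ring are cut, leading to the tethered bis(cyclobutenone) A7, 1-methoxypropyne A8 and 1-(triisopropylsiloxy)propyne A9. In the forward key step, heating A7 first with less than one equivalent of A8 and then with A9 would take each terminus through a vinylketene, a ketene–alkyne cycloadduct and a dienylketene to a resorcinol monoether, giving A10. In its favour, the resorcinol regiochemistry is reliably set and the ring A/ring B difference (methyl ether against silyl ether) is created in the ring-forming step itself. Against it, the differentiation depends on a deficiency of A8 and is therefore statistical, A10 holds only two oxygens per ring so that four more have to be introduced later, and A7 and the ynol ethers are laborious and sensitive. On structure the chosen plan is ahead, because the full oxygenation is in place before the coupling. On mechanism the statistical element is comparable to the mono-alkylation of 9, though there the excess reagent is simply recovered, and the two plans are equal in having no stereochemical issue. On step economy the chosen plan is shorter.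

Key step: step 6

Assumption: the target has no stereocentre, so nothing stereochemical is assigned; the crude bromide 11 (freed only from excess 9) and the air-sensitive hexaphenol 14 are carried on without purification and are treated as intermediates that are not isolated.

## Route

Step 1
Reactants: 1 2,5-dimethylbenzene-1,3-diol (2,5-dimethylresorcinol)
Product: 2 1,3-bis(methoxymethoxy)-2,5-dimethylbenzene
Conditions: MOMCl (2.5 equiv), EtN(iPr)2 (3 equiv), CH2Cl2, 0 °C → rt
Reagents that add atoms: chloromethyl methyl ether (MOMCl), COCCl
Why: Acetalisation of both phenols with an alkoxymethyl chloride and a hindered amine base is standard; the MOM groups placed here later flank the methyl that is to be metalated.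

Step 2
Reactants: 2 1,3-bis(methoxymethoxy)-2,5-dimethylbenzene
Product: 3 1,5-dibromo-2,4-bis(methoxymethoxy)-3,6-dimethylbenzene
Conditions: NBS (2.05 equiv), MeCN, 0 °C → rt, dark
Reagents that add atoms: N-bromosuccinimide, O=C1CCC(=O)N1Br
Why: Electrophilic aromatic bromination; the two remaining ring positions are each ortho to one acetal ether and para to the other, so both should brominate readily, and the polar, acid-free medium should disfavour radical side-chain bromination and acetal loss.

Step 3
Reactants: 3 1,5-dibromo-2,4-bis(methoxymethoxy)-3,6-dimethylbenzene
Product: 6 4,6-bis(methoxymethoxy)-2,5-dimethylbenzene-1,3-diol, via dilithioarene 4 (not isolated), via bis(dimethyl boronate) 5 (not isolated)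
Conditions: t-BuLi (4.4 equiv), Et2O–THF, −78 °C; B(OMe)3, −78 °C → rt; AcOH, 30% H2O2, 0 °C → rt
Reagents that add atoms: hydrogen peroxide, OO (t-BuLi, [Li]C(C)(C)C, and trimethyl borate, COB(OC)OC, supply only the lithium of 4 and the boron and methoxy groups of 5)
Why: Bromine–lithium exchange, borylation and oxidative 1,2-migration of aryl from boron to oxygen is the standard conversion of an aryl bromide into a phenol; each aryllithium is held by the neighbouring MOM oxygen, and the weakly acidic peroxide medium should spare both the acetals and the electron-rich product.

Step 4
Reactants: 6 4,6-bis(methoxymethoxy)-2,5-dimethylbenzene-1,3-diol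
Product: 7 unit A, 1,3-dimethoxy-4,6-bis(methoxymethoxy)-2,5-dimethylbenzene
Conditions: MeI (3 equiv), K2CO3 (4 equiv), DMF, rt → 40 °C
Reagents that add atoms: iodomethane, CI
Why: Williamson O-methylation of the two phenols; this puts the methyl ethers beside the methyl that is to survive as the ring A methyl and leaves the acetal ethers beside the methyl that is to react.

Step 5
Reactants: 6 4,6-bis(methoxymethoxy)-2,5-dimethylbenzene-1,3-diol
Product: 8 unit B, 1,2,4,5-tetrakis(methoxymethoxy)-3,6-dimethylbenzene
Conditions: NaH (2.5 equiv), MOMCl (2.5 equiv), THF–DMF, 0 °C → rt
Reagents that add atoms: chloromethyl methyl ether (MOMCl), COCCl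
Why: O-alkylation of the sodium phenoxides with the alkoxymethyl chloride; the product is symmetrical, so its two methyl groups are equivalent.

Step 6
Reactants: 7 unit A, 1,3-dimethoxy-4,6-bis(methoxymethoxy)-2,5-dimethylbenzene; 8 unit B, 1,2,4,5-tetrakis(methoxymethoxy)-3,6-dimethylbenzene; 9 1,12-dibromododecane
Product: 13 1-[3,5-dimethoxy-2,6-bis(methoxymethoxy)-4-methylphenyl]-14-[2,3,5,6-tetrakis(methoxymethoxy)-4-methylphenyl]tetradecane, via unit A benzylpotassium 10 (not isolated), via ω-bromotridecyl arene 11 (not isolated), via unit B benzylpotassium 12 (not isolated)
Conditions: a) 7, n-BuLi/KOt-Bu (1.05 equiv each), 2,2,6,6-tetramethylpiperidine (0.2 equiv), THF, −78 °C; cannulated into 9 (4 equiv), THF, −78 → −40 °C; NH4Cl quench, excess 9 distilled off bulb-to-bulb, residue used crude; b) 8 (1.5 equiv), n-BuLi/KOt-Bu (1.4 equiv each), THF, −78 °C; then crude 11, −78 → −20 °C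
Reagents that add atoms: none
Why: The reaction type is lateral metalation of alkoxytoluenes with a mixed lithium–potassium base followed by alkylation with a primary bromide; since every ring position of 7 and 8 is substituted, the base can only remove a benzylic proton, and the benzylpotassium then displaces a bromide of 9 by SN2. In 7 the methyl between the two acetal ethers should react, because the MOM oxygens chelate the metal and withdraw electron density more strongly than methyl ethers, and the catalytic amine shuttles protons so that the anion can settle at this better stabilised position (10). Inverse addition to a fourfold excess of 9 should stop at mono-alkylation (11), and the excess is removed before the second stage so that 12 meets a single electrophile. Unit A is used first on purpose: the electrophile 11 then carries only the less acidic methoxy-flanked methyl, so proton transfer to the incoming anion is not expected. Symmetrical 8 raises no site question and is metalated only once because the base is kept below one equivalent. No ring is closed, because anion and bromide are never present in the same molecule, and no stereocentre is formed. The low temperature should suppress E2 loss of HBr and attack of a benzyl anion on its own acetal; the two new bonds are C1–C2 and C13–C14 of the tether.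

Step 7
Reactants: 13 1-[3,5-dimethoxy-2,6-bis(methoxymethoxy)-4-methylphenyl]-14-[2,3,5,6-tetrakis(methoxymethoxy)-4-methylphenyl]tetradecane
Product: 15 2,5-dihydroxy-3-[14-(2-hydroxy-5-methoxy-4-methyl-3,6-dioxocyclohexa-1,4-dien-1-yl)tetradecyl]-6-methylcyclohexa-2,5-diene-1,4-dione (CNP0130251.0), via hexaphenol 14 (not isolated)
Conditions: a) 3 M HCl, MeOH–THF, 50 °C, Ar, then evaporation; b) (NH4)2Ce(NO3)6 (4.2 equiv), MeCN–H2O, 0 °C
Reagents that add atoms: water, O
Why: Acid-catalysed acetal exchange removes the six MOM groups and leaves the two aryl methyl ethers; tetravalent cerium then oxidises the ring B tetrol to the dihydroxyquinone and a para methoxy/hydroxy pair of ring A to the quinone with loss of methanol (oxidative demethylation). Either para pair of ring A, and even an ortho-quinone after tautomerisation, leads to the same hydroxy-methoxy-quinone, so no regiocontrol is needed; 14 is not isolated because its tetrol ring would oxidise in air.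

## Compound list

1 | 2,5-dimethylbenzene-1,3-diol (2,5-dimethylresorcinol) | Cc1cc(O)c(C)c(O)c1 | starting material
2 | 1,3-bis(methoxymethoxy)-2,5-dimethylbenzene | COCOc1cc(C)cc(OCOC)c1C | intermediate
3 | 1,5-dibromo-2,4-bis(methoxymethoxy)-3,6-dimethylbenzene | COCOc1c(C)c(OCOC)c(Br)c(C)c1Br | intermediate
4 | [4,6-bis(methoxymethoxy)-2,5-dimethyl-1,3-phenylene]dilithium | COCOc1c(C)c(OCOC)c([Li])c(C)c1[Li] | intermediate
5 | tetramethyl [4,6-bis(methoxymethoxy)-2,5-dimethyl-1,3-phenylene]diboronate | COCOc1c(C)c(OCOC)c(B(OC)OC)c(C)c1B(OC)OC | intermediate
6 | 4,6-bis(methoxymethoxy)-2,5-dimethylbenzene-1,3-diol | COCOc1c(C)c(OCOC)c(O)c(C)c1O | intermediate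
7 | unit A, 1,3-dimethoxy-4,6-bis(methoxymethoxy)-2,5-dimethylbenzene | Cc1c(OC)c(OCOC)c(C)c(OCOC)c1OC | intermediate
8 | unit B, 1,2,4,5-tetrakis(methoxymethoxy)-3,6-dimethylbenzene | Cc1c(OCOC)c(OCOC)c(C)c(OCOC)c1OCOC | intermediate
9 | 1,12-dibromododecane | BrCCCCCCCCCCCCBr | starting material
10 | [3,5-dimethoxy-2,6-bis(methoxymethoxy)-4-methylbenzyl]potassium | COCOc1c(OC)c(C)c(OC)c(OCOC)c1C[K] | intermediate
11 | 3-(13-bromotridecyl)-1,5-dimethoxy-2,4-bis(methoxymethoxy)-6-methylbenzene | COCOc1c(OC)c(C)c(OC)c(OCOC)c1CCCCCCCCCCCCCBr | intermediate
12 | [2,3,5,6-tetrakis(methoxymethoxy)-4-methylbenzyl]potassium | [K]Cc1c(OCOC)c(OCOC)c(C)c(OCOC)c1OCOC | intermediate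
13 | 1-[3,5-dimethoxy-2,6-bis(methoxymethoxy)-4-methylphenyl]-14-[2,3,5,6-tetrakis(methoxymethoxy)-4-methylphenyl]tetradecane | COCOc1c(OC)c(C)c(OC)c(OCOC)c1CCCCCCCCCCCCCCc1c(OCOC)c(OCOC)c(C)c(OCOC)c1OCOC | intermediate
14 | 3-[14-(2,6-dihydroxy-3,5-dimethoxy-4-methylphenyl)tetradecyl]-6-methylbenzene-1,2,4,5-tetrol | Oc1c(OC)c(C)c(OC)c(O)c1CCCCCCCCCCCCCCc1c(O)c(O)c(C)c(O)c1O | intermediate
15 | 2,5-dihydroxy-3-[14-(2-hydroxy-5-methoxy-4-methyl-3,6-dioxocyclohexa-1,4-dien-1-yl)tetradecyl]-6-methylcyclohexa-2,5-diene-1,4-dione (CNP0130251.0) | COC1=C(C)C(=O)C(O)=C(CCCCCCCCCCCCCCC2=C(O)C(=O)C(C)=C(O)C2=O)C1=O | target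

## Step count and least certain steps

Total: 7 steps. Step 6 comprises two alkylation stages run back to back, and step 7 a deprotection and an oxidation run back to back. Longest linear sequence: 6 steps (1, 2, 3, 4 or 5, 6, 7).

Step 6 (key step). What may go wrong: incomplete discrimination between the two methyl groups of 7 during metalation, because the advantage of two acetal ethers over two methyl ethers in chelation and inductive effect is modest. Lesser risks are double alkylation of 9, elimination of HBr from the bromide, and a second metalation of ring B. The fallback blocks the spectator methyl sterically instead of relying on coordination; it sets out from 6 and comes back to the route at 13. Silylation of 6 with iPr3SiOTf and 2,6-lutidine would give 2,4-bis(methoxymethoxy)-3,6-dimethyl-1,5-bis(triisopropylsilyloxy)benzene F1, in which the spectator methyl lies between two bulky, non-coordinating silyl ethers. Lateral lithiation of F1 with s-BuLi in THF at −78 °C and alkylation with excess 9 would give 3-(13-bromotridecyl)-2,4-bis(methoxymethoxy)-6-methyl-1,5-bis(triisopropylsilyloxy)benzene F2. Reaction of F2 with 12 would give 1-[2,6-bis(methoxymethoxy)-4-methyl-3,5-bis(triisopropylsilyloxy)phenyl]-14-[2,3,5,6-tetrakis(methoxymethoxy)-4-methylphenyl]tetradecane F3. Bu4NF would free 4,6-bis(methoxymethoxy)-2-methyl-5-{14-[2,3,5,6-tetrakis(methoxymethoxy)-4-methylphenyl]tetradecyl}benzene-1,3-diol F4, and methylation of F4 with MeI/K2CO3 would rejoin the route at 13.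

Step 3. What may go wrong: an incomplete second bromine–lithium exchange, or protonation of the dilithio species, leading to partial hydrodebromination; and over-oxidation of the electron-rich resorcinol by the peroxide. The fallback sets out from 3 and comes back at 6: a palladium-catalysed hydroxylation with KOH (Pd2(dba)3 as source of zerovalent palladium, 2-di-tert-butylphosphino-2′,4′,6′-triisopropylbiphenyl, 1,4-dioxane–H2O, 100 °C, careful neutralisation on work-up). It would form both C–O bonds by cross-coupling and needs neither an organolithium nor a peroxide. No new compound arises on this path, which is entered as F0.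

Step 7. What may go wrong: degradation of the hydroxyquinone rings by excess tetravalent cerium, or uncontrolled air oxidation of the polyphenol before the oxidant is added, giving partly oxidised mixtures. The fallback reverses the order of the two operations; it sets out from 13 and comes back at 15. Oxidation of 13 with (NH4)2Ce(NO3)6 in MeCN–H2O at 0 °C should give the bis(quinone) that still carries three MOM groups, 2,5-bis(methoxymethoxy)-3-{14-[5-methoxy-2-(methoxymethoxy)-4-methyl-3,6-dioxocyclohexa-1,4-dien-1-yl]tetradecyl}-6-methylcyclohexa-2,5-diene-1,4-dione F5. Both para pairs of ring A again converge on one product. Dilute aqueous HCl in THF at rt would then hydrolyse the three vinylogous acetal esters of F5 and rejoin the route at 15; methanol is kept out of this stage so that the hydroxyquinones are not etherified.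

Step 2. What may go wrong: loss of MOM groups through traces of HBr, or radical bromination of a methyl group in competition with ring bromination. The fallback changes the order of protection and halogenation; it sets out from 1 and comes back at 3. Bromination of 1 with Br2 in AcOH–CHCl3 at 0 °C would give 4,6-dibromo-2,5-dimethylbenzene-1,3-diol F6, and MOM protection of F6 (NaH, MOMCl, THF–DMF) would rejoin the route at 3.

## Further compounds

F1 | step 6 | 2,4-bis(methoxymethoxy)-3,6-dimethyl-1,5-bis(triisopropylsilyloxy)benzene | COCOc1c(O[Si](C(C)C)(C(C)C)C(C)C)c(C)c(O[Si](C(C)C)(C(C)C)C(C)C)c(OCOC)c1C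
F2 | step 6 | 3-(13-bromotridecyl)-2,4-bis(methoxymethoxy)-6-methyl-1,5-bis(triisopropylsilyloxy)benzene | COCOc1c(O[Si](C(C)C)(C(C)C)C(C)C)c(C)c(O[Si](C(C)C)(C(C)C)C(C)C)c(OCOC)c1CCCCCCCCCCCCCBr
F3 | step 6 | 1-[2,6-bis(methoxymethoxy)-4-methyl-3,5-bis(triisopropylsilyloxy)phenyl]-14-[2,3,5,6-tetrakis(methoxymethoxy)-4-methylphenyl]tetradecane | COCOc1c(O[Si](C(C)C)(C(C)C)C(C)C)c(C)c(O[Si](C(C)C)(C(C)C)C(C)C)c(OCOC)c1CCCCCCCCCCCCCCc1c(OCOC)c(OCOC)c(C)c(OCOC)c1OCOC
F4 | step 6 | 4,6-bis(methoxymethoxy)-2-methyl-5-{14-[2,3,5,6-tetrakis(methoxymethoxy)-4-methylphenyl]tetradecyl}benzene-1,3-diol | COCOc1c(O)c(C)c(O)c(OCOC)c1CCCCCCCCCCCCCCc1c(OCOC)c(OCOC)c(C)c(OCOC)c1OCOC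
F0 | step 3 | none | none
F5 | step 7 | 2,5-bis(methoxymethoxy)-3-{14-[5-methoxy-2-(methoxymethoxy)-4-methyl-3,6-dioxocyclohexa-1,4-dien-1-yl]tetradecyl}-6-methylcyclohexa-2,5-diene-1,4-dione | COCOC1=C(CCCCCCCCCCCCCCC2=C(OCOC)C(=O)C(C)=C(OCOC)C2=O)C(=O)C(OC)=C(C)C1=O
F6 | step 2 | 4,6-dibromo-2,5-dimethylbenzene-1,3-diol | Cc1c(Br)c(O)c(C)c(O)c1Br
A1 | alternative 1 | (4E,20E)-tetracosa-4,20-diene-3,22-dione | CCC(=O)/C=C/CCCCCCCCCCCCCC/C=C/C(=O)CC
A2 | alternative 1 | dimethyl malonate | COC(=O)CC(=O)OC
A3 | alternative 1 | tethered bis(methyl 6-alkyl-3-methyl-2,4-dioxocyclohexane-1-carboxylate), ring stereocentres unassigned | COC(=O)C1C(CCCCCCCCCCCCCCC2CC(=O)C(C)C(=O)C2C(=O)OC)CC(=O)C(C)C1=O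
A4 | alternative 1 | 5,5'-(tetradecane-1,14-diyl)bis(2-methylbenzene-1,3-diol) | Cc1c(O)cc(CCCCCCCCCCCCCCc2cc(O)c(C)c(O)c2)cc1O
A5 | alternative 2 | tetradecane-1,14-diyl-linked bis[4-(2-tert-butoxy-1-alkylvinyl)-4-hydroxy-2-methylcyclobut-2-en-1-one], one ring 3-methoxy and the other 3-benzyloxy, carbinol centres and alkene geometry unassigned | COC1=C(C)C(=O)C1(O)C(=COC(C)(C)C)CCCCCCCCCCCCCCC(=COC(C)(C)C)C1(O)C(OCc2ccccc2)=C(C)C1=O
A6 | alternative 2 | bis(hydroquinone) with tert-butoxy beside the tether and methoxy or benzyloxy beside the methyl | COc1c(C)c(O)c(OC(C)(C)C)c(CCCCCCCCCCCCCCc2c(OC(C)(C)C)c(O)c(C)c(OCc3ccccc3)c2O)c1O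
A7 | alternative 3 | 3,3'-(tetradecane-1,14-diyl)bis(cyclobut-2-en-1-one) | O=C1C=C(CCCCCCCCCCCCCCC2=CC(=O)C2)C1
A8 | alternative 3 | 1-methoxypropyne | CC#COC
A9 | alternative 3 | 1-(triisopropylsiloxy)propyne | CC#CO[Si](C(C)C)(C(C)C)C(C)C
A10 | alternative 3 | 5-alkyl-3-methoxy-2-methylphenol tethered to 5-alkyl-2-methyl-3-(triisopropylsiloxy)phenol | COc1cc(CCCCCCCCCCCCCCc2cc(O)c(C)c(O[Si](C(C)C)(C(C)C)C(C)C)c2)cc(O)c1C
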